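The slowness of the last readings in the eta flask is what I have to explain: L goes from 52.1 % at 10.0 min to 53.5 % at 15.0 min.

| setting | eta | epsilon | flask |
|---|---|---|---|
| D | 0.015 M | 0.015 M | 0.015 M |
| Q | 3 equiv | 3 equiv | 3.00 equiv |
| temperature | 5 °C | 0 °C | 5 °C |
| remark | the very flask that is asked about, followed so far | run made earlier |  |
| time |  |  | 25 min |

| run | time / min | L / % |
|---|---|---|
| eta | 1.33 | 23.4 |
| eta | 2.00 | 30.1 |
| eta | 3.00 | 36.7 |
| eta | 5.00 | 44.1 |
| eta | 10.0 | 52.1 |
| eta | 15.0 | 53.5 |
| epsilon | 1.33 | 19.5 |
| epsilon | 2.00 | 26.4 |
| epsilon | 3.00 | 33.9 |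
| epsilon | 5.00 | 43.4 |
| epsilon | 10.0 | 56.5 |
| epsilon | 15.0 | 60.2 |

(each reading ± 0.5 percentage points)

- summer: change nothing and wait 12 min more
- midnight: at 25 min raise the temperature by 10 K, then wait 12 min
- spring: at 25 min add Q, 100 % of the amount charged, then wait 12 min
- noon: at 25 min add D, 50.0 % of the amount charged, then wait 12 min

- L, in percent of the D first charged, at 25 min
- the remedy with the largest gain of L, or "none" below 2 percentage points (summer / midnight / spring / noon / none)
- L present, in percent of the D first charged, after spring
- L present, in percent of the D first charged, after noon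

- a species is counted by the D in it: one J counts as two
- amounts and yields of L count J too
- the volume of additions can be left aside
- candidate steps: Q + L -> Z; D + Q -> L; D + L <-> J; Q -> E
- in an amount of L, one J counts as one L

The candidate steps are these: D with Q gives L, Q with L gives Z, D and L bind reversibly to J, and Q alone goes to E.

The bench rule says that Q charged at 3 equiv is in excess, so I freeze [Q] and treat D as pseudo-first-order. The first eta reading gives 0.200 min⁻¹, so L should reach 95.0 % at 15.0 min, but the reading is 53.5 %. The rule fails there. As a reading, and a rough one given the scatter, the rate of rise falls by a factor of 62.8. Unconverted D, with Z taken as small, falls by a factor of 2.15. I put the remaining factor of about 29.2 on [Q], so I take [Q] as the thing that does not stay constant. The colder epsilon flask starts lower, at 19.5 % against 23.4 %, yet ends higher, at 60.2 % against 53.5 %, which fits a loss of Q that gains more from warmth than D + Q does.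

So I freeze something else: I assume that at fixed temperature a charge of Q dies by itself in first order, its use on D set aside, and so converts the same fraction of whatever D it meets. I call 46.5 % the survival factor, the fraction of D that outlives one charge of Q. This value is a reading, taken at 15.0 min with Z taken as small. I expect L near 53.5 % at 25 min. Summer, midnight and noon bring no Q, so they start no new charge. Spring brings one equal charge, which leaves 21.6 % and puts L plus Z at 78.4 %.

The forecast gives 54 %, spring, 66 % after spring and 54.3 % after noon: “Fresh Q converts much of the remaining D”. My figure for spring includes Z and stands higher than its 66 %.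

The flask gives 54.0 %, and spring gains 19 percentage points, reaching 72.7 %, while noon gives 54.1 %.

    Q + L → Z (k = 0.481 M⁻¹ min⁻¹, Ea = 60.0 kJ mol⁻¹)
    D + Q → L (k = 5.51 M⁻¹ min⁻¹, Ea = 37.0 kJ mol⁻¹)
    D + L ⇌ J, settled at all times (K = 27.9 M⁻¹, ΔH = −5.00 kJ mol⁻¹)
    Q → E (k = 0.219 min⁻¹, Ea = 89.0 kJ mol⁻¹)
    (constants at 5 °C)

At 25.0 min the asked flask holds 37 % of its D as free D and 0.16 % of its Q: Q, charged in excess, is the first to run out, the limiting reagent here. L after spring lies 5.7 points below my 78.4 % for L plus Z. The neighbouring flask with 7.50 equiv of Q has 2.50 charges, so 46.5 % puts its L plus Z at 85.3 %. At 25.0 min it holds L at 76.4 % and Z at 10.7 %, together 87.1 %.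

The earlier runs and the new flask are calculated for substances that don't exist; scatter was added.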